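**Assumption:** both enantiomers of methyl lactate and of citronellol are taken as commercial. Atom labels C1–C20 in the explanations follow halimane numbering of the target: C4 = ester-bearing quaternary carbon, C5 = ring-fusion CH, C8 = ring CHMe, C9 = ring quaternary carbon, C10 = ring-fusion sp2 carbon, C13 = side-chain CHMe. The target is (4S,5S,8R,9S,13R).

## Retrosynthetic overview

1. Ring A is closed last: the C1=C10 enone comes from intramolecular aldol condensation of a 1,5-diketone, whose C2 carbonyl is installed by Wacker oxidation of an (E)-propenyl group.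
2. C8 and C9: methyl cuprate addition to a 6-substituted 2-methylcyclohex-2-enone (ring B), with the enolate trapped by a five-carbon iodide cut from (R)-citronellol (which carries C13).
3. C4–C5 bond and both stereocentres (key step): C–O cross-coupling of the dienyl triflate of 2-methylcyclohex-2-enone with a lactate-derived (R)-allylic alcohol, then Claisen rearrangement of the allyl dienyl ether.
4. Ring order: ring B is bought; ring A is formed in the final step.

## Route

**Step 1**
Reactants: 1 methyl (2R)-2-hydroxypropanoate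
Product: 2 methyl (2R)-2-{[tert-butyl(dimethyl)silyl]oxy}propanoate
Conditions: TBSCl, imidazole, CH2Cl2, 0 °C → rt
Reagents that add atoms: tert-butyldimethylsilyl chloride, CC(C)(C)[Si](C)(C)Cl
Why: Imidazole-promoted silyl ether formation protects the hydroxyl without touching the lactate stereocentre.

**Step 2**
Reactants: 2 methyl (2R)-2-{[tert-butyl(dimethyl)silyl]oxy}propanoate; 3 methyl 2-(triphenylphosphoranylidene)propanoate
Product: 5 methyl (2E,4R)-4-{[tert-butyl(dimethyl)silyl]oxy}-2-methylpent-2-enoate, via silyloxy aldehyde 4 (not isolated)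
Conditions: iBu2AlH, CH2Cl2, −78 °C; then 3, −78 °C → rt
Reagents that add atoms: none
Why: Low-temperature half-reduction gives the configurationally labile aldehyde, which the stabilised ylide olefinates in the same pot (Wittig reaction) to the (E)-trisubstituted enoate without racemisation.

**Step 3**
Reactants: 5 methyl (2E,4R)-4-{[tert-butyl(dimethyl)silyl]oxy}-2-methylpent-2-enoate
Product: 6 methyl (2E,4R)-4-hydroxy-2-methylpent-2-enoate
Conditions: HF·pyridine, THF, 0 °C → rt
Reagents that add atoms: none
Why: Fluoride-mediated silyl ether cleavage under non-basic conditions frees the allylic alcohol while leaving the enoate geometry and the stereocentre intact.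

**Step 4**
Reactants: 7 2-methylcyclohex-2-en-1-one
Product: 9 6-methylcyclohexa-1,5-dien-1-yl trifluoromethanesulfonate, via lithium dienolate 8 (not isolated)
Conditions: LiN(iPr)2, THF, −78 °C; PhNTf2, −78 → 0 °C
Reagents that add atoms: N-phenylbis(trifluoromethanesulfonimide), O=S(=O)(N(c1ccccc1)S(=O)(=O)C(F)(F)F)C(F)(F)F
Why: Kinetic α′-deprotonation gives the cross-conjugated dienolate, which is O-sulfonylated (enol triflate formation) to a regiodefined 2-triflyloxy-1,3-diene.

**Step 5**
Reactants: 9 6-methylcyclohexa-1,5-dien-1-yl trifluoromethanesulfonate; 6 methyl (2E,4R)-4-hydroxy-2-methylpent-2-enoate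
Product: 11 methyl (2S,3E)-2-methyl-2-[(1R)-3-methyl-2-oxocyclohex-3-en-1-yl]pent-3-enoate, via allyl dienyl ether 10 (not isolated)
Conditions: Pd2(dba)3 (2.5 mol %), tBuBrettPhos (6 mol %), K3PO4, toluene, 60 °C; Celite filtration; then xylenes, 140 °C
Reagents that add atoms: none
Why: Proposed new method: zerovalent palladium bearing the bulky biarylphosphine adds oxidatively to the C–OTf bond of 9, the phosphate-generated alkoxide of 6 binds, and C(sp2)–O reductive elimination (which the ligand makes faster than β-hydride elimination) gives allyl dienyl ether 10 (closest known reactions: palladium/biarylphosphine etherification of aryl halides with secondary alcohols, palladium coupling of enol triflates with phenols, and the copper-catalysed vinyl iodide–allylic alcohol coupling/Claisen domino); 10 then undergoes a Claisen rearrangement through a chair transition state with the carbinol methyl equatorial (axial would clash with the Z-methyl of the enoate), so the (R)-carbinol centre is relayed to C4 (S) and C5 (ester cis to H-5) on an achiral diene that exerts no bias of its own.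

**Step 6**
Reactants: 12 (3R)-3,7-dimethyloct-6-en-1-ol
Product: 13 tert-butyl{[(3R)-3,7-dimethyloct-6-en-1-yl]oxy}dimethylsilane
Conditions: TBSCl, imidazole, DMF, rt
Reagents that add atoms: tert-butyldimethylsilyl chloride, CC(C)(C)[Si](C)(C)Cl
Why: Routine silylation of the primary alcohol, which must survive the cuprate and enolate chemistry of step 9.

**Step 7**
Reactants: 13 tert-butyl{[(3R)-3,7-dimethyloct-6-en-1-yl]oxy}dimethylsilane
Product: 15 (4R)-6-{[tert-butyl(dimethyl)silyl]oxy}-4-methylhexanoic acid, via aldehyde 14 (not isolated)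
Conditions: RuCl3·xH2O (2 mol %), NaIO4, MeCN/EtOAc/H2O, rt
Reagents that add atoms: sodium periodate, [Na+].[O-]I(=O)(=O)=O; water, O
Why: RuO4 oxidative cleavage (Sharpless conditions) cuts the trisubstituted alkene to the acid and leaves the remote stereocentre untouched.

**Step 8**
Reactants: 15 (4R)-6-{[tert-butyl(dimethyl)silyl]oxy}-4-methylhexanoic acid
Product: 16 tert-butyl{[(3S)-5-iodo-3-methylpentyl]oxy}dimethylsilane
Conditions: PhI(OAc)2, I2, cyclohexane, hν (tungsten lamp), reflux
Reagents that add atoms: iodine, II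
Why: Suárez iododecarboxylation (radical Hunsdiecker-type reaction via the acyl hypoiodite) excises one carbon and gives the primary iodide; the descriptor changes from R to S only because of CIP priorities.

**Step 9**
Reactants: 11 methyl (2S,3E)-2-methyl-2-[(1R)-3-methyl-2-oxocyclohex-3-en-1-yl]pent-3-enoate; 16 tert-butyl{[(3S)-5-iodo-3-methylpentyl]oxy}dimethylsilane
Product: 18 methyl (2S,3E)-2-[(1R,3S,4R)-3-[(3R)-5-{[tert-butyl(dimethyl)silyl]oxy}-3-methylpentyl]-3,4-dimethyl-2-oxocyclohexyl]-2-methylpent-3-enoate, via lithium enolate 17 (not isolated)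
Conditions: Me2CuLi (from MeLi, CuI), Et2O, −78 → −20 °C; then 16, HMPA/THF, −20 °C → rt
Reagents that add atoms: lithium dimethylcuprate, [Li+].C[Cu-]C (made from methyllithium, [Li]C)
Why: Conjugate addition–enolate alkylation: the cuprate adds axially (anti-parallel) to the enone whose bulky α′ substituent is equatorial, putting the C8 methyl cis to it, and the regiodefined enolate is then alkylated by 16 anti to that new methyl and to the α′ substituent, setting C9.

**Step 10**
Reactants: 18 methyl (2S,3E)-2-[(1R,3S,4R)-3-[(3R)-5-{[tert-butyl(dimethyl)silyl]oxy}-3-methylpentyl]-3,4-dimethyl-2-oxocyclohexyl]-2-methylpent-3-enoate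
Product: 20 methyl (2S)-2-[(1R,3S,4R)-3-[(3R)-5-hydroxy-3-methylpentyl]-3,4-dimethyl-2-oxocyclohexyl]-2-methyl-4-oxopentanoate, via silyl diketone 19 (not isolated)
Conditions: Pd(OAc)2 (5 mol %), 1,4-benzoquinone, aq HClO4 (0.3 M), MeCN/H2O 7:1, rt
Reagents that add atoms: water, O
Why: Wacker oxidation of the internal (E)-alkene puts the oxygen on the carbon remote from the quaternary, ester-bearing centre (steric and inductive bias) to give the methyl ketone, and the aqueous acid then hydrolyses the silyl ether in the same pot.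

**Step 11**
Reactants: 20 methyl (2S)-2-[(1R,3S,4R)-3-[(3R)-5-hydroxy-3-methylpentyl]-3,4-dimethyl-2-oxocyclohexyl]-2-methyl-4-oxopentanoate
Product: 22 methyl (1S,5S,6R,8aS)-5-[(3R)-5-hydroxy-3-methylpentyl]-1,5,6-trimethyl-3-oxo-1,2,3,5,6,7,8,8a-octahydronaphthalene-1-carboxylate, via ketol 21 (not isolated)
Conditions: NaOMe (0.3 equiv), MeOH, 0 °C → rt, stopped at full conversion
Reagents that add atoms: none
Why: Intramolecular aldol condensation (Robinson-type closure): the methyl ketone enolate adds to the ring ketone and E1cB loss of water gives the enone, while the hindered C5 methine next to the quaternary C4 is not expected to exchange under brief, mild base.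

## Compound list

1 | methyl (2R)-2-hydroxypropanoate (methyl (R)-lactate) | C[C@@H](O)C(=O)OC | starting material
2 | methyl (2R)-2-{[tert-butyl(dimethyl)silyl]oxy}propanoate | C[C@@H](O[Si](C)(C)C(C)(C)C)C(=O)OC | intermediate
3 | methyl 2-(triphenylphosphoranylidene)propanoate | COC(=O)C(C)=P(c1ccccc1)(c1ccccc1)c1ccccc1 | starting material
4 | (2R)-2-{[tert-butyl(dimethyl)silyl]oxy}propanal | C[C@@H](O[Si](C)(C)C(C)(C)C)C=O | intermediate
5 | methyl (2E,4R)-4-{[tert-butyl(dimethyl)silyl]oxy}-2-methylpent-2-enoate | C[C@@H](O[Si](C)(C)C(C)(C)C)/C=C(\C)C(=O)OC | intermediate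
6 | methyl (2E,4R)-4-hydroxy-2-methylpent-2-enoate | C[C@@H](O)/C=C(\C)C(=O)OC | intermediate
7 | 2-methylcyclohex-2-en-1-one | CC1=CCCCC1=O | starting material
8 | lithium 6-methylcyclohexa-1,5-dien-1-olate | CC1=CCCC=C1[O-].[Li+] | intermediate
9 | 6-methylcyclohexa-1,5-dien-1-yl trifluoromethanesulfonate | CC1=CCCC=C1OS(=O)(=O)C(F)(F)F | intermediate
10 | methyl (2E,4R)-2-methyl-4-[(6-methylcyclohexa-1,5-dien-1-yl)oxy]pent-2-enoate | COC(=O)/C(C)=C/[C@@H](C)OC1=CCCC=C1C | intermediate
11 | methyl (2S,3E)-2-methyl-2-[(1R)-3-methyl-2-oxocyclohex-3-en-1-yl]pent-3-enoate | COC(=O)[C@@](C)(/C=C/C)[C@H]1CCC=C(C)C1=O | intermediate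
12 | (3R)-3,7-dimethyloct-6-en-1-ol ((R)-citronellol) | CC(C)=CCC[C@@H](C)CCO | starting material
13 | tert-butyl{[(3R)-3,7-dimethyloct-6-en-1-yl]oxy}dimethylsilane | CC(C)=CCC[C@@H](C)CCO[Si](C)(C)C(C)(C)C | intermediate
14 | (4R)-6-{[tert-butyl(dimethyl)silyl]oxy}-4-methylhexanal | O=CCC[C@@H](C)CCO[Si](C)(C)C(C)(C)C | intermediate
15 | (4R)-6-{[tert-butyl(dimethyl)silyl]oxy}-4-methylhexanoic acid | OC(=O)CC[C@@H](C)CCO[Si](C)(C)C(C)(C)C | intermediate
16 | tert-butyl{[(3S)-5-iodo-3-methylpentyl]oxy}dimethylsilane | ICC[C@@H](C)CCO[Si](C)(C)C(C)(C)C | intermediate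
17 | lithium (3R,6R)-6-[(2S,3E)-1-methoxy-2-methyl-1-oxopent-3-en-2-yl]-2,3-dimethylcyclohex-1-en-1-olate | COC(=O)[C@@](C)(/C=C/C)[C@H]1CC[C@@H](C)C(C)=C1[O-].[Li+] | intermediate
18 | methyl (2S,3E)-2-[(1R,3S,4R)-3-[(3R)-5-{[tert-butyl(dimethyl)silyl]oxy}-3-methylpentyl]-3,4-dimethyl-2-oxocyclohexyl]-2-methylpent-3-enoate | COC(=O)[C@@](C)(/C=C/C)[C@H]1CC[C@@H](C)[C@](C)(CC[C@@H](C)CCO[Si](C)(C)C(C)(C)C)C1=O | intermediate
19 | methyl (2S)-2-[(1R,3S,4R)-3-[(3R)-5-{[tert-butyl(dimethyl)silyl]oxy}-3-methylpentyl]-3,4-dimethyl-2-oxocyclohexyl]-2-methyl-4-oxopentanoate | COC(=O)[C@@](C)(CC(C)=O)[C@H]1CC[C@@H](C)[C@](C)(CC[C@@H](C)CCO[Si](C)(C)C(C)(C)C)C1=O | intermediate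
20 | methyl (2S)-2-[(1R,3S,4R)-3-[(3R)-5-hydroxy-3-methylpentyl]-3,4-dimethyl-2-oxocyclohexyl]-2-methyl-4-oxopentanoate | COC(=O)[C@@](C)(CC(C)=O)[C@H]1CC[C@@H](C)[C@](C)(CC[C@@H](C)CCO)C1=O | intermediate
21 | methyl (1S,4aR,5S,6R,8aR)-4a-hydroxy-5-[(3R)-5-hydroxy-3-methylpentyl]-1,5,6-trimethyl-3-oxodecahydronaphthalene-1-carboxylate (drawn as the cis-fused ketol; the carbinol configuration is lost on dehydration) | COC(=O)[C@@]1(C)CC(=O)C[C@@]2(O)[C@@H]1CC[C@@H](C)[C@]2(C)CC[C@@H](C)CCO | intermediate
22 | methyl (1S,5S,6R,8aS)-5-[(3R)-5-hydroxy-3-methylpentyl]-1,5,6-trimethyl-3-oxo-1,2,3,5,6,7,8,8a-octahydronaphthalene-1-carboxylate (CNP0157174.1) | COC(=O)[C@@]1(C)CC(=O)C=C2[C@@H]1CC[C@@H](C)[C@]2(C)CC[C@@H](C)CCO | target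

## Step count and risks

Total step count: 11. Longest linear sequence: 7 steps (1, 2, 3, 5, 9, 10, 11).

The three steps most likely to fail:

**Step 5 (proposed new C–O coupling with in-flask Claisen).** The risks are β-hydride elimination of the palladium alkoxide, base-induced isomerisation of the γ-hydroxy enoate, ionisation of 10 by zerovalent palladium, and leakage through a boat transition state that would give the C5 epimer. Fallback with known chemistry: setting out from triflate 9, halide exchange (NaI, Ni(cod)2 cat., DMA/THF, rt) gives 1-iodo-6-methylcyclohexa-1,5-diene F1. F1 and alcohol 6 are then joined by the established copper-catalysed vinyl iodide–allylic alcohol etherification (CuI 10 mol %, 3,4,7,8-tetramethyl-1,10-phenanthroline, Cs2CO3, toluene, 80 → 120 °C), a known domino C–O coupling/Claisen process. This comes back to the route at allyl dienyl ether 10, which rearranges to 11 on continued heating.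

**Step 9 (conjugate addition, then alkylation of a tetrasubstituted enolate with an unactivated primary iodide).** The risks are low conversion in the alkylation, proton transfer that would scramble C5, and incomplete 3,6-cis selectivity in the cuprate addition. Fallback that replaces the alkylation by an aldol bond formation: setting out from enone 11, Me2CuLi addition followed by Me3SiCl/Et3N gives the trimethylsilyl enol ether F2. Iodide 16 is converted by Kornblum oxidation (NaHCO3, DMSO, 110 °C) into (3S)-5-{[tert-butyl(dimethyl)silyl]oxy}-3-methylpentanal F3. Mukaiyama aldol addition of F2 to F3 (TiCl4, CH2Cl2, −78 °C, aldehyde again anti to the C8 methyl) gives the β-hydroxy ketone F4 as carbinol epimers. Phenyl chlorothionoformate/pyridine converts F4 into the O-phenyl thionocarbonate F5, and Barton–McCombie deoxygenation (Bu3SnH, AIBN, toluene, 90 °C) comes back to the route at ketone 18.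

**Step 11 (aldol condensation on a hindered ketone).** The risk is epimerisation at C5, through the ring-ketone enolate before closure or through the dienolate of the product; a rough conformational count suggests the two C5 epimers are close in energy, so equilibration would erode the ratio. Fallback that avoids equilibrating base: setting out from 20, re-silylation (TBSCl, imidazole) gives 19, now isolated. Kinetic enolisation with in-situ trapping (LiN(iPr)2, Me3SiCl, THF, −78 °C) gives the terminal trimethylsilyl enol ether F6. Intramolecular Mukaiyama aldol addition (TiCl4, CH2Cl2, −78 °C) gives the silyl-protected ketol F7. Dehydration with the Burgess reagent (benzene, 50 °C) gives the silyl-protected enone F8, and HF·pyridine comes back to the route at target 22.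

## Further compounds

F1 | step 5 | 1-iodo-6-methylcyclohexa-1,5-diene | CC1=CCCC=C1I
F2 | step 9 | methyl (2S,3E)-2-[(1R,4R)-3,4-dimethyl-2-[(trimethylsilyl)oxy]cyclohex-2-en-1-yl]-2-methylpent-3-enoate | COC(=O)[C@@](C)(/C=C/C)[C@H]1CC[C@@H](C)C(C)=C1O[Si](C)(C)C
F3 | step 9 | (3S)-5-{[tert-butyl(dimethyl)silyl]oxy}-3-methylpentanal | O=CC[C@@H](C)CCO[Si](C)(C)C(C)(C)C
F4 | step 9 | aldol adduct: ketone 18 carrying a hydroxyl on the side-chain carbon bonded to the ring (both carbinol epimers) | COC(=O)[C@@](C)(/C=C/C)[C@H]1CC[C@@H](C)[C@](C)(C(O)C[C@@H](C)CCO[Si](C)(C)C(C)(C)C)C1=O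
F5 | step 9 | O-phenyl thionocarbonate of F4 | COC(=O)[C@@](C)(/C=C/C)[C@H]1CC[C@@H](C)[C@](C)(C(OC(=S)Oc2ccccc2)C[C@@H](C)CCO[Si](C)(C)C(C)(C)C)C1=O
F6 | step 11 | terminal trimethylsilyl enol ether of the methyl ketone of 19 | COC(=O)[C@@](C)(CC(=C)O[Si](C)(C)C)[C@H]1CC[C@@H](C)[C@](C)(CC[C@@H](C)CCO[Si](C)(C)C(C)(C)C)C1=O
F7 | step 11 | tert-butyldimethylsilyl ether (primary oxygen) of ketol 21 | COC(=O)[C@@]1(C)CC(=O)C[C@@]2(O)[C@@H]1CC[C@@H](C)[C@]2(C)CC[C@@H](C)CCO[Si](C)(C)C(C)(C)C
F8 | step 11 | tert-butyldimethylsilyl ether (primary oxygen) of target 22 | COC(=O)[C@@]1(C)CC(=O)C=C2[C@@H]1CC[C@@H](C)[C@]2(C)CC[C@@H](C)CCO[Si](C)(C)C(C)(C)C
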